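**Small charge.** With the reagent X charged at 0.12 M, the product Q barely shows. Z is the substrate and G the main product. At the last reading, Tuesday's run gives Q 0.1% and Thursday's 0.1%, each less than the scatter of 0.5 percentage points. Now X is to go much higher.

| setting | Tuesday's | Thursday's | teal | violet | green | amber | red |
|---|---|---|---|---|---|---|---|
| Z | 0.60 M | 0.80 M | 0.40 M | 0.40 M | 0.40 M | 0.40 M | 0.40 M |
| X | 0.12 M | 0.12 M | 0.120 M | 0.200 M | 0.300 M | 0.400 M | 0.600 M |
| remark | run made earlier | run made earlier |  |  |  |  |  |
| time |  |  | 15 h | 15 h | 15 h | 15 h | 15 h |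

- Tuesday's (time / h: G / %, Q / %, J / %): 1.33: 1.0, 0.1, 1.1; 2.50: 2.9, 0, 0; 4.00: 4.0, 0, 0; 5.00: 4.2, 0.3, 0.1; 6.00: 6.7, 0.3, 0; 8.00: 7.7, 0, 0.8; 10.0: 7.9, 0.1, 0.7
- Thursday's (time / h: G / %, Q / %, J / %): 0.500: 0, 0.3, 0.3; 1.33: 1.9, 0.6, 0; 2.50: 3.9, 0, 0.5; 4.00: 4.3, 0, 0; 5.00: 5.0, 0.2, 0; 8.00: 6.5, 0, 0; 10.0: 7.4, 0.1, 0.5

(scatter of a reading: 0.5 percentage points)

- "hardly changes" means that all values lie within two and a half points (for a concentration: within two and a half percent of the largest)

1. share of G in all that became G or Q or J or D for teal, violet, green, amber, red, in this order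
2. how that number moves from the first to the last of them (rises, then falls / rises all the way / hardly changes / falls all the way / falls, then rises)

**Side ratio.** Both last readings together give 0.109 M⁻¹. This is my side ratio s, the Q made per G made, divided by the concentration of X, a selectivity factor. It is a reading, and a rough one. Counting G against Q and nothing else, the share of G is 1/(1 + sX).

**My bracket.** The upper edge assumes that Q takes no more X than G does, so the ratio seen at the small charge holds across the row and the share stays at 98.7%. The lower edge assumes that Q takes one X more, so the ratio grows in step with X. That joins the small-charge end to red, at 0.600 M, where the share is 93.9%. The two runs share one charge of X and cannot choose between the edges. I commit to the lower one: a fall of 4.8 points across the row, beyond the margin for "hardly changes". D has no readings, so it stands outside this bracket.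

**The forecast.** It gives 95% for teal and 95% for red, and its shape is "hardly changes", since “the simplest expectation is that the share stays flat near 95%”. For red, that lies inside my bracket, but we differ on the shape.

**The result.**

    Z + X → G (k = 2.90 × 10⁻⁵ M⁻¹ s⁻¹)
    Z + 2 X → Q (k = 3.70 × 10⁻⁶ M⁻² s⁻¹)
    G ⇌ J (K = 2.20, k = 6.00 × 10⁻⁷ s⁻¹)
    G → D (k = 4.90 × 10⁻⁶ s⁻¹)

The row runs from 84.0% on teal to 79.0% on red, so it falls all the way, and red ends below my lower edge. At 15.0 h, red holds D at 7.23%. Counting as made G whatever has become J or D, s times red's charge gives 0.0654, and red's Q over its G, J and D together is 0.0620. For violet, s times the charge gives 0.0218, and the same measured ratio is 0.0199.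

The numbers in the tables are simulated for an exercise; the scatter is artificial.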